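## The problem

The target is an 18-membered cyclophane built from four benzene rings: ring A (trioxygenated, on the carbinol carbon), ring B (para-phenylene), ring C (2-aryloxy-3-hydroxy) and ring D (meta-phenylene). The ring is held together by two diaryl ether oxygens (A–O–B and C–O–D), a CH2CH2 bridge (B–C) and a CH2–CH(OH) bridge (D–A). Both ethers are crowded, each sitting next to a free hydroxyl, and the one on ring C is flanked on its other side by the ethylene chain. The only stereocentre is the (S)-configured benzylic carbinol; nothing else in the molecule can relay stereochemistry to it, so a reagent must set it and every later step must leave it alone. That carbinol is para to the free C4 hydroxyl of ring A, so acid or base can ionise it through a quinone methide and palladium with hydrogen can cleave its C–O bond. Ring A is also a catechol and will not tolerate oxidants or basic air once it is free. The enabling feature is that ring A carries its aryloxy group at C5 directly ortho to the free C4 hydroxyl: a 2-aryloxyphenol is what oxidative phenol coupling delivers. The O(ring B)–C5(ring A) bond can therefore be made by oxidising a ring A phenol and letting the ring B phenol oxygen add, which closes the macrocycle at the same time.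

## Retrosynthesis

**Unveiling the target.** Target 26 is traced to its silyl ether 25 (O–Si cut) and 25 to macrocycle 24, which carries two chlorines on ring B and benzyl ethers on rings A and C (two C–Cl and two O–benzyl cuts). The p-hydroxybenzylic alcohol is freed last and under buffered fluoride, because it is the most fragile group in the molecule. One buffered hydrogenolysis clears everything else.

**Third oxygen of ring A.** The C3–O bond of ring A in 24 is cut back to a C–Br bond in benzyl ether 22, and 22 to bromophenol 21. An ether oxygen already in place at C3 during the ring closure would look shorter. It would not work: an ortho alkoxy group stabilises the cation at its own carbon and draws the nucleophile there, giving a quinone monoketal instead of the aryloxy dienone. With bromine at both ortho positions ring A is symmetric, so the ring closure has no regiochemical choice, and the bromine that survives is the handle for the hydroxyl. The forward steps are a phenol benzylation and a Miyaura borylation–oxidation that must take the C–Br bond and leave the two flanked C–Cl bonds.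

**Ring closure.** The O–C5(ring A) bond of 21 is cut to give the open bisphenol 19; in the forward direction the bromodienone 20 lies between them. Ring C is also a 2-aryloxyphenol, but its phenol has a free para position and its partner oxygen sits on a ring that cannot carry blocking halogens, so the C–O–D ether is better made early between small fragments. Ring A is a para-substituted phenol like a tyrosine and ring B is a para-substituted phenol whose two ortho positions can hold removable chlorines. This is the substitution pattern on which anodic or thallium trinitrate oxidation and zinc reduction are established. Precursor 19 is acyclic and is assembled from four monocyclic arenes. The forward reaction must oxidise ring A and not ring B, add oxygen and not carbon, and spare the silylated carbinol.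

**Stereocentre and phenol unmasking.** Bisphenol 19 comes from the fully silylated 18 by cleavage of two aryl O–Si bonds, 18 from (S)-alcohol 17, and 17 from ketone 16 by a C–H cut at the carbinol carbon. Silyl ethers of 2,6-dihalophenols are cleaved by buffered fluoride much faster than a secondary alkyl silyl ether. The two phenols can therefore be freed without touching the carbinol, the benzyl ether or any C–halogen bond; benzyl or allyl groups on these phenols would clash with the halogens or with the palladium steps. The ketone has an aryl group on one side and an arylmethyl group on the other, which is the size difference a Corey–Bakshi–Shibata reduction needs.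

**Carbinol carbon–CH2 bond.** Ketone 16 is traced to racemic alcohol 15, and 15 is cut between the carbinol carbon and the ring D methylene into benzylic bromide 11 and aldehyde 13. The zinc reagent 14 made from 11 is neutral enough to tolerate aryl bromides, aryl chlorides and aryl silyl ethers, which an enolate arylation or a magnesium reagent would not. Aldehyde 13 is the silyl ether of commercial 12.

**Bibenzyl bridge.** Bromide 11 comes from alcohol 10 and ester 9. Ester 9 is cut at the CH2–C(ring B) bond into styrene 5 and aryl bromide 7, joined in the forward direction through alkylborane 8 by a B-alkyl Suzuki–Miyaura coupling. A Wittig route would need four steps to a ring B phosphonium salt and then an alkene reduction in the presence of C–Cl bonds and a benzyl ether. The Suzuki route gives the saturated bridge directly and needs only the silyl ether 7 of commercial 6.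

**Ring C–ring D ether.** Styrene 5 comes from aldehyde 4 by methylenation. Aldehyde 4 is cut at the O–C(ring D) bond into phenol 2 and methyl 3-bromobenzoate 3 (Ullmann coupling), and 2 is the 3-O-benzyl ether of 1. The most hindered ether of the target is thus made first, on the smallest possible substrates, where a moderate result costs least.

## Roads not taken

**Alternative 1:** The cut is the bond between the benzylic CH2 and C3 of ring D. In the forward direction the enolate of the ring A methyl ketone in seco bromo ketone A1 is arylated intramolecularly by the ring D bromide under palladium catalysis, giving macrocyclic deoxybenzoin A2. Asymmetric reduction and hydrogenolysis finish the synthesis.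
- Merits: ring A enters with all three oxygens in place, both diaryl ethers are made between small fragments, no halogen is put on and taken off, and the endgame is short. In step count this road is better than the chosen one.
- Weak points: enolate arylation has little precedent as a macrocyclisation. It needs a strong base and heat at high dilution, where catalyst turnover drops. The product A2 is more acidic than the starting methyl ketone, so it is deprotonated and can be arylated again or oligomerise. The stereocentre would have to be set on a macrocyclic ketone whose two flanks are held by the ring, a situation in which reagent control is untested.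
- Comparison: the chosen plan pays about three extra operations (halogen handling and the late hydroxylation). In return its ring closure is a known reaction on a known substitution pattern and its stereocentre is set on a flexible open-chain ketone.

**Alternative 2:** The cut is the bond between the ethylene CH2 and C1 of ring C, with ring C held at the cyclohexenone oxidation level. The primary alkylzinc made from the iodide of seco compound A3 couples with the enol triflate in the same molecule under PdCl2(dppf), giving macrocycle A4. Ring C is aromatised afterwards.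
- Merits: alkylzinc–enol triflate coupling is dependable, and the crowded ring C ether is made as an enol ether of a dione, which avoids copper chemistry on a hindered phenol.
- Weak points: the zinc reagent must be formed at high dilution beside a vinylogous acyl triflate that is itself an electrophile. The enone A4 must then be dehydrogenated to a phenol late, on a macrocycle carrying benzyl ethers, a benzylic silyl ether and electron-rich rings. That is two uncertain operations at the most valuable stage.
- Comparison: the chosen plan also adjusts an oxidation level late (C–Br to C–OH), but does so by borylation and peroxide oxidation, which is routine. It gives up the easier ring C ether that this alternative offers and accepts an Ullmann coupling instead.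

**Alternative 3:** The cut is the O–C2 bond of ring C. The ring D phenoxide of seco compound A5 displaces fluoride ortho to a formyl group and gives macrocycle A6. A Baeyer–Villiger or Dakin oxidation then turns the formyl group into the C3 hydroxyl.
- Merits: nucleophilic aromatic substitution is among the most reliable closures for cyclophane diaryl ethers. It involves no redox chemistry at the closure, leaves the stereocentre alone, makes the hardest ether intramolecularly, and lets ring A carry all its oxygens from the start. As a ring closure it is at least as safe as the anodic one, and the route is probably no longer.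
- Weak points: the fluoride is activated by a single ortho formyl group and flanked by the ethylene chain, so the substitution needs heat and base on an aldehyde-bearing substrate. The A–O–B ether must be made intermolecularly on the trioxygenated ring. The closing oxidation of A6 is uncertain: with only one ortho aryloxy donor, aryl migration competes with hydride migration to the acid, and a peracid is used in the presence of electron-rich rings.
- Comparison: the chosen plan closes the ring at room temperature in neutral methanol by using the phenol and aryloxy pattern that ring A already has, so no carbon has to be excised afterwards. Its post-closure steps are standard, whereas this alternative ends on an oxidation of doubtful migratory preference.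

Key step: step 14

Remark on the chemistry: the usual order of oxidation potentials (2,6-dibromophenol below 2,6-dichlorophenol) is assumed to hold in 19; 9-BBN adducts and zinc reagents are drawn as monomers.

## Route

Step 1
Reactants: 1 2,3-dihydroxybenzaldehyde
Product: 2 3-(benzyloxy)-2-hydroxybenzaldehyde
Conditions: NaH (2.2 equiv), DMSO, rt; then BnBr (1.0 equiv), rt
Reagents that add atoms: benzyl bromide, BrCc1ccccc1
Why: Williamson etherification of the dianion; the 2-oxide is conjugated with and chelated to the formyl group, so the 3-oxide is the more nucleophilic and takes the single equivalent of benzyl bromide.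

Step 2
Reactants: 2 3-(benzyloxy)-2-hydroxybenzaldehyde; 3 methyl 3-bromobenzoate
Product: 4 methyl 3-[2-(benzyloxy)-6-formylphenoxy]benzoate
Conditions: CuI (10 mol%), picolinic acid (20 mol%), K3PO4, DMSO, 90 °C
Reagents that add atoms: none
Why: Ullmann-type O-arylation under monovalent copper; the picolinate ligand system couples ortho,ortho'-disubstituted phenols, the ester activates the aryl bromide, and the aldehyde is not enolisable.

Step 3
Reactants: 4 methyl 3-[2-(benzyloxy)-6-formylphenoxy]benzoate
Product: 5 methyl 3-[2-(benzyloxy)-6-ethenylphenoxy]benzoate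
Conditions: Ph3PCH3Br, KOtBu, THF, 0 °C
Reagents that add atoms: methyltriphenylphosphonium bromide, C[P+](c1ccccc1)(c1ccccc1)c1ccccc1.[Br-]
Why: Wittig methylenation; the unstabilised ylide reacts with the aldehyde far faster than with the aryl ester.

Step 4
Reactants: 6 4-bromo-2,6-dichlorophenol
Product: 7 (4-bromo-2,6-dichlorophenoxy)tri(propan-2-yl)silane
Conditions: i-Pr3SiOTf, 2,6-lutidine, CH2Cl2, 0 °C to rt
Reagents that add atoms: tri(propan-2-yl)silyl trifluoromethanesulfonate, CC(C)[Si](OS(=O)(=O)C(F)(F)F)(C(C)C)C(C)C
Why: O-silylation of a hindered, acidic phenol with a silyl triflate; the bulky silyl group flanked by two chlorines should survive the coupling, hydride and organozinc steps yet leave easily with fluoride.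

Step 5
Reactants: 5 methyl 3-[2-(benzyloxy)-6-ethenylphenoxy]benzoate; 7 (4-bromo-2,6-dichlorophenoxy)tri(propan-2-yl)silane
Product: 9 methyl 3-{2-(benzyloxy)-6-[2-(3,5-dichloro-4-{[tri(propan-2-yl)silyl]oxy}phenyl)ethyl]phenoxy}benzoate, via alkylborane 8 (not isolated)
Conditions: 9-BBN, THF, 0 °C to rt; then 7, PdCl2(dppf) (5 mol%), K3PO4, DMF, 50 °C
Reagents that add atoms: none
Why: anti-Markovnikov hydroboration of the styrene followed by B-alkyl Suzuki–Miyaura coupling; the dppf ligand suppresses beta-hydride elimination, the C–Br bond reacts while the flanked C–Cl bonds do not, and the nearly anhydrous base spares the ester and the aryl silyl ether.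

Step 6
Reactants: 9 methyl 3-{2-(benzyloxy)-6-[2-(3,5-dichloro-4-{[tri(propan-2-yl)silyl]oxy}phenyl)ethyl]phenoxy}benzoate
Product: 10 (3-{2-(benzyloxy)-6-[2-(3,5-dichloro-4-{[tri(propan-2-yl)silyl]oxy}phenyl)ethyl]phenoxy}phenyl)methanol
Conditions: i-Bu2AlH (2.5 equiv), CH2Cl2, −78 to 0 °C; aq potassium sodium tartrate
Reagents that add atoms: none
Why: hydride reduction of the aryl ester to the benzylic alcohol; aryl chlorides, the benzyl ether and the aryl silyl ether are inert to the aluminium hydride at this temperature.

Step 7
Reactants: 10 (3-{2-(benzyloxy)-6-[2-(3,5-dichloro-4-{[tri(propan-2-yl)silyl]oxy}phenyl)ethyl]phenoxy}phenyl)methanol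
Product: 11 [4-(2-{3-(benzyloxy)-2-[3-(bromomethyl)phenoxy]phenyl}ethyl)-2,6-dichlorophenoxy]tri(propan-2-yl)silane
Conditions: CBr4, PPh3, CH2Cl2, 0 °C
Reagents that add atoms: carbon tetrabromide, BrC(Br)(Br)Br
Why: Appel bromination of a primary benzylic alcohol under neutral conditions, which no other group in the molecule answers to.

Step 8
Reactants: 12 3,5-dibromo-4-hydroxybenzaldehyde
Product: 13 3,5-dibromo-4-{[tri(propan-2-yl)silyl]oxy}benzaldehyde
Conditions: i-Pr3SiOTf, 2,6-lutidine, CH2Cl2, 0 °C
Reagents that add atoms: tri(propan-2-yl)silyl trifluoromethanesulfonate, CC(C)[Si](OS(=O)(=O)C(F)(F)F)(C(C)C)C(C)C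
Why: O-silylation as in step 4; capping the acidic phenol restores the electrophilicity of the aldehyde and removes the proton that would quench the zinc reagent.

Step 9
Reactants: 11 [4-(2-{3-(benzyloxy)-2-[3-(bromomethyl)phenoxy]phenyl}ethyl)-2,6-dichlorophenoxy]tri(propan-2-yl)silane; 13 3,5-dibromo-4-{[tri(propan-2-yl)silyl]oxy}benzaldehyde
Product: 15 rac-2-(3-{2-(benzyloxy)-6-[2-(3,5-dichloro-4-{[tri(propan-2-yl)silyl]oxy}phenyl)ethyl]phenoxy}phenyl)-1-(3,5-dibromo-4-{[tri(propan-2-yl)silyl]oxy}phenyl)ethan-1-ol, via benzylic zinc bromide 14 (not isolated)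
Conditions: Zn dust (activated with BrCH2CH2Br and Me3SiCl), LiCl, THF, 0 °C to rt; then 13, 0 °C to rt; aq NH4Cl
Reagents that add atoms: none
Why: lithium chloride-promoted zinc insertion into the benzylic bromide and 1,2-addition of the benzylic zinc halide to an electron-poor aromatic aldehyde; the reagent tolerates aryl bromides, aryl chlorides and silyl ethers, and the alcohol is formed racemic on purpose.

Step 10
Reactants: 15 rac-2-(3-{2-(benzyloxy)-6-[2-(3,5-dichloro-4-{[tri(propan-2-yl)silyl]oxy}phenyl)ethyl]phenoxy}phenyl)-1-(3,5-dibromo-4-{[tri(propan-2-yl)silyl]oxy}phenyl)ethan-1-ol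
Product: 16 2-(3-{2-(benzyloxy)-6-[2-(3,5-dichloro-4-{[tri(propan-2-yl)silyl]oxy}phenyl)ethyl]phenoxy}phenyl)-1-(3,5-dibromo-4-{[tri(propan-2-yl)silyl]oxy}phenyl)ethan-1-one
Conditions: Dess–Martin periodinane, NaHCO3, CH2Cl2, rt
Reagents that add atoms: none
Why: Dess–Martin oxidation of a secondary benzylic alcohol under buffered, near-neutral conditions that keep the labile aryl silyl ether para to the new ketone.

Step 11
Reactants: 16 2-(3-{2-(benzyloxy)-6-[2-(3,5-dichloro-4-{[tri(propan-2-yl)silyl]oxy}phenyl)ethyl]phenoxy}phenyl)-1-(3,5-dibromo-4-{[tri(propan-2-yl)silyl]oxy}phenyl)ethan-1-one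
Product: 17 (1S)-2-(3-{2-(benzyloxy)-6-[2-(3,5-dichloro-4-{[tri(propan-2-yl)silyl]oxy}phenyl)ethyl]phenoxy}phenyl)-1-(3,5-dibromo-4-{[tri(propan-2-yl)silyl]oxy}phenyl)ethan-1-ol
Conditions: (R)-2-methyl-CBS-oxazaborolidine (20 mol%), BH3·SMe2, THF, −20 °C, slow addition of 16
Reagents that add atoms: none
Why: Corey–Bakshi–Shibata reduction; the aryl group takes the large-group position and the arylmethyl group the small one, so the (R)-catalyst delivers hydride to the Re face and gives the (S)-alcohol, as acetophenone gives (S)-1-phenylethanol with the same catalyst.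

Step 12
Reactants: 17 (1S)-2-(3-{2-(benzyloxy)-6-[2-(3,5-dichloro-4-{[tri(propan-2-yl)silyl]oxy}phenyl)ethyl]phenoxy}phenyl)-1-(3,5-dibromo-4-{[tri(propan-2-yl)silyl]oxy}phenyl)ethan-1-ol
Product: 18 tert-butyl[(1S)-2-(3-{2-(benzyloxy)-6-[2-(3,5-dichloro-4-{[tri(propan-2-yl)silyl]oxy}phenyl)ethyl]phenoxy}phenyl)-1-(3,5-dibromo-4-{[tri(propan-2-yl)silyl]oxy}phenyl)ethoxy]dimethylsilane
Conditions: t-BuMe2SiOTf, 2,6-lutidine, CH2Cl2, −78 to 0 °C
Reagents that add atoms: tert-butyldimethylsilyl trifluoromethanesulfonate, CC(C)(C)[Si](C)(C)OS(=O)(=O)C(F)(F)F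
Why: O-silylation of the secondary alcohol with a silyl triflate and a hindered base; no C–O bond at the stereocentre is broken, so the configuration is retained.

Step 13
Reactants: 18 tert-butyl[(1S)-2-(3-{2-(benzyloxy)-6-[2-(3,5-dichloro-4-{[tri(propan-2-yl)silyl]oxy}phenyl)ethyl]phenoxy}phenyl)-1-(3,5-dibromo-4-{[tri(propan-2-yl)silyl]oxy}phenyl)ethoxy]dimethylsilane
Product: 19 2,6-dibromo-4-[(1S)-2-(3-{2-(benzyloxy)-6-[2-(3,5-dichloro-4-hydroxyphenyl)ethyl]phenoxy}phenyl)-1-{[tert-butyl(dimethyl)silyl]oxy}ethyl]phenol (seco bisphenol)
Conditions: Bu4NF (2.2 equiv), AcOH (2.2 equiv), THF, 0 °C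
Reagents that add atoms: none
Why: chemoselective desilylation; 2,6-dihalophenoxides are good leaving groups from silicon, so buffered fluoride should cleave both aryl silyl ethers at 0 °C while the hindered secondary alkyl silyl ether stays.

Step 14
Reactants: 19 2,6-dibromo-4-[(1S)-2-(3-{2-(benzyloxy)-6-[2-(3,5-dichloro-4-hydroxyphenyl)ethyl]phenoxy}phenyl)-1-{[tert-butyl(dimethyl)silyl]oxy}ethyl]phenol (seco bisphenol)
Product: 21 macrocyclic diaryl ether (ring A 3-bromo-4-hydroxy-5-aryloxy; ring B 3,5-dichloro; ring C benzyl ether; (S)-carbinol as tert-butyldimethylsilyl ether), via bromodienone 20 (not isolated)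
Conditions: constant-current electrolysis (glassy-carbon anode, Pt cathode, undivided cell, about 2.2 F per mol), LiClO4 (0.1 M), MeOH, 1 mM in 19, rt; evaporate; then Zn dust, AcOH, THF, rt
Reagents that add atoms: none
Why: Two-electron anodic oxidation of the ring A 2,6-dibromophenol gives a phenoxonium ion; the ring B phenol oxygen adds to one of the two equivalent bromine-bearing ortho carbons (18-exo-trig closure of the macrocycle) to give the 6-aryloxy-2,6-dibromocyclohexa-2,4-dienone 20, and zinc in acetic acid then expels bromide from the sp3 carbon and rearomatises ring A to the 2-aryloxy-6-bromophenol 21. The closest known reaction type is the anodic or thallium trinitrate oxidation of ortho,ortho'-dihalogenated phenols to aryloxy dienones followed by zinc reduction, which has closed isodityrosine-type macrocycles from a dibromophenol and a dichlorophenol. Ring A should be the ring oxidised because a dibromophenol is oxidised at lower potential than a dichlorophenol, and the two chlorines block C-attack on ring B and leave its oxygen as the only nucleophilic site. Because both ortho carbons of ring A carry bromine there is no regiochemical choice, and an ortho alkoxy group, which would draw the nucleophile to its own carbon, is deliberately absent. Capture at the para carbon, by methanol or by the ring B oxygen, gives quinol ethers that zinc returns to 19, so that path costs conversion and not material. The sp3 carbon of 20 forms without control and is erased on reduction, so no new stereocentre remains, and the silylated carbinol has no free hydroxyl through which the side chain could fragment. High dilution and a charge limited to about two faradays per mole should hold back oligomers and oxidation of the dialkoxy ring C.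

Step 15
Reactants: 21 macrocyclic diaryl ether (ring A 3-bromo-4-hydroxy-5-aryloxy; ring B 3,5-dichloro; ring C benzyl ether; (S)-carbinol as tert-butyldimethylsilyl ether)
Product: 22 ring A 4-O-benzyl ether of 21 (ring A 3-bromo-4-benzyloxy-5-aryloxy)
Conditions: BnBr, K2CO3, DMF, rt
Reagents that add atoms: benzyl bromide, BrCc1ccccc1
Why: Williamson etherification of the only free phenol; capping it allows the palladium step that follows and gives a group that leaves in the final hydrogenolysis.

Step 16
Reactants: 22 ring A 4-O-benzyl ether of 21 (ring A 3-bromo-4-benzyloxy-5-aryloxy)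
Product: 24 macrocycle with ring A 3-hydroxy-4-benzyloxy-5-aryloxy (ring B 3,5-dichloro; ring C benzyl ether; (S)-silyl ether), via pinacol boronate 23 (not isolated)
Conditions: B2pin2, PdCl2(dppf) (10 mol%), KOAc, 1,4-dioxane, 90 °C; then 30% H2O2, aq NaOH, THF, 0 °C
Reagents that add atoms: hydrogen peroxide, OO
Why: Miyaura borylation of the aryl bromide and oxidation of the C–B bond to C–OH with retention at carbon; with dppf, zerovalent palladium inserts into C–Br and not into the two C–Cl bonds, each of which is flanked by the ether oxygen.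

Step 17
Reactants: 24 macrocycle with ring A 3-hydroxy-4-benzyloxy-5-aryloxy (ring B 3,5-dichloro; ring C benzyl ether; (S)-silyl ether)
Product: 25 (S)-O-tert-butyldimethylsilyl ether of the target
Conditions: H2 (1 atm), 10% Pd/C, NaOAc, EtOAc–MeOH, rt
Reagents that add atoms: none
Why: catalytic hydrogenolysis of two aryl C–Cl bonds and two aryl benzyl ethers; the acetate buffer takes up the HCl, so the benzylic C–O bond, which is shielded as a silyl ether, is not activated by acid.

Step 18
Reactants: 25 (S)-O-tert-butyldimethylsilyl ether of the target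
Product: 26 CNP0333307.1 (target; (S)-carbinol)
Conditions: Bu4NF, AcOH, THF, 0 °C to rt, argon
Reagents that add atoms: none
Why: fluoride cleavage of the secondary silyl ether at silicon, so the C–O bond and its configuration are untouched; the acetic acid buffer and inert gas protect the catechol and the p-hydroxybenzylic alcohol from base and air.

## Compound list

1 | 2,3-dihydroxybenzaldehyde | O=Cc1cccc(O)c1O | starting material
2 | 3-(benzyloxy)-2-hydroxybenzaldehyde | O=Cc1cccc(OCc2ccccc2)c1O | intermediate
3 | methyl 3-bromobenzoate | COC(=O)c1cccc(Br)c1 | starting material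
4 | methyl 3-[2-(benzyloxy)-6-formylphenoxy]benzoate | O=Cc1cccc(OCc2ccccc2)c1Oc1cccc(c1)C(=O)OC | intermediate
5 | methyl 3-[2-(benzyloxy)-6-ethenylphenoxy]benzoate | C=Cc1cccc(OCc2ccccc2)c1Oc1cccc(c1)C(=O)OC | intermediate
6 | 4-bromo-2,6-dichlorophenol | Oc1c(Cl)cc(Br)cc1Cl | starting material
7 | (4-bromo-2,6-dichlorophenoxy)tri(propan-2-yl)silane | CC(C)[Si](C(C)C)(C(C)C)Oc1c(Cl)cc(Br)cc1Cl | intermediate
8 | methyl 3-{2-(benzyloxy)-6-[2-(9-borabicyclo[3.3.1]nonan-9-yl)ethyl]phenoxy}benzoate (alkylborane, not isolated) | COC(=O)c1cccc(c1)Oc1c(OCc2ccccc2)cccc1CCB1C2CCCC1CCC2 | intermediate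
9 | methyl 3-{2-(benzyloxy)-6-[2-(3,5-dichloro-4-{[tri(propan-2-yl)silyl]oxy}phenyl)ethyl]phenoxy}benzoate | CC(C)[Si](C(C)C)(C(C)C)Oc1c(Cl)cc(cc1Cl)CCc1cccc(OCc2ccccc2)c1Oc1cccc(c1)C(=O)OC | intermediate
10 | (3-{2-(benzyloxy)-6-[2-(3,5-dichloro-4-{[tri(propan-2-yl)silyl]oxy}phenyl)ethyl]phenoxy}phenyl)methanol | CC(C)[Si](C(C)C)(C(C)C)Oc1c(Cl)cc(cc1Cl)CCc1cccc(OCc2ccccc2)c1Oc1cccc(c1)CO | intermediate
11 | [4-(2-{3-(benzyloxy)-2-[3-(bromomethyl)phenoxy]phenyl}ethyl)-2,6-dichlorophenoxy]tri(propan-2-yl)silane | CC(C)[Si](C(C)C)(C(C)C)Oc1c(Cl)cc(cc1Cl)CCc1cccc(OCc2ccccc2)c1Oc1cccc(c1)CBr | intermediate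
12 | 3,5-dibromo-4-hydroxybenzaldehyde | O=Cc1cc(Br)c(O)c(Br)c1 | starting material
13 | 3,5-dibromo-4-{[tri(propan-2-yl)silyl]oxy}benzaldehyde | O=Cc1cc(Br)c(O[Si](C(C)C)(C(C)C)C(C)C)c(Br)c1 | intermediate
14 | benzylic zinc bromide from 11 (not isolated) | CC(C)[Si](C(C)C)(C(C)C)Oc1c(Cl)cc(cc1Cl)CCc1cccc(OCc2ccccc2)c1Oc1cccc(c1)C[Zn]Br | intermediate
15 | rac-2-(3-{2-(benzyloxy)-6-[2-(3,5-dichloro-4-{[tri(propan-2-yl)silyl]oxy}phenyl)ethyl]phenoxy}phenyl)-1-(3,5-dibromo-4-{[tri(propan-2-yl)silyl]oxy}phenyl)ethan-1-ol | CC(C)[Si](C(C)C)(C(C)C)Oc1c(Cl)cc(cc1Cl)CCc1cccc(OCc2ccccc2)c1Oc1cccc(c1)CC(O)c1cc(Br)c(O[Si](C(C)C)(C(C)C)C(C)C)c(Br)c1 | intermediate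
16 | 2-(3-{2-(benzyloxy)-6-[2-(3,5-dichloro-4-{[tri(propan-2-yl)silyl]oxy}phenyl)ethyl]phenoxy}phenyl)-1-(3,5-dibromo-4-{[tri(propan-2-yl)silyl]oxy}phenyl)ethan-1-one | CC(C)[Si](C(C)C)(C(C)C)Oc1c(Cl)cc(cc1Cl)CCc1cccc(OCc2ccccc2)c1Oc1cccc(c1)CC(=O)c1cc(Br)c(O[Si](C(C)C)(C(C)C)C(C)C)c(Br)c1 | intermediate
17 | (1S)-2-(3-{2-(benzyloxy)-6-[2-(3,5-dichloro-4-{[tri(propan-2-yl)silyl]oxy}phenyl)ethyl]phenoxy}phenyl)-1-(3,5-dibromo-4-{[tri(propan-2-yl)silyl]oxy}phenyl)ethan-1-ol | CC(C)[Si](C(C)C)(C(C)C)Oc1c(Cl)cc(cc1Cl)CCc1cccc(OCc2ccccc2)c1Oc1cccc(c1)C[C@H](O)c1cc(Br)c(O[Si](C(C)C)(C(C)C)C(C)C)c(Br)c1 | intermediate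
18 | tert-butyldimethylsilyl ether of 17, (S) | CC(C)[Si](C(C)C)(C(C)C)Oc1c(Cl)cc(cc1Cl)CCc1cccc(OCc2ccccc2)c1Oc1cccc(c1)C[C@H](O[Si](C)(C)C(C)(C)C)c1cc(Br)c(O[Si](C(C)C)(C(C)C)C(C)C)c(Br)c1 | intermediate
19 | seco bisphenol, (S)-silyl ether, ring A 3,5-dibromo-4-hydroxy, ring B 3,5-dichloro-4-hydroxy | Oc1c(Cl)cc(cc1Cl)CCc1cccc(OCc2ccccc2)c1Oc1cccc(c1)C[C@H](O[Si](C)(C)C(C)(C)C)c1cc(Br)c(O)c(Br)c1 | intermediate
20 | macrocyclic bromodienone (ring A as 6-aryloxy-2,6-dibromocyclohexa-2,4-dienone; sp3 ring carbon uncontrolled; carbinol S; not isolated) | O=C1C(Br)=CC2=CC1(Br)Oc1c(Cl)cc(cc1Cl)CCc1cccc(OCc3ccccc3)c1Oc1cccc(c1)C[C@@H]2O[Si](C)(C)C(C)(C)C | intermediate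
21 | macrocyclic diaryl ether, ring A 3-bromo-4-hydroxy-5-aryloxy, ring B 3,5-dichloro, ring C benzyl ether, (S)-silyl ether | Brc1cc2cc(c1O)Oc1c(Cl)cc(cc1Cl)CCc1cccc(OCc3ccccc3)c1Oc1cccc(c1)C[C@@H]2O[Si](C)(C)C(C)(C)C | intermediate
22 | ring A 4-O-benzyl ether of 21 | Brc1cc2cc(c1OCc1ccccc1)Oc1c(Cl)cc(cc1Cl)CCc1cccc(OCc3ccccc3)c1Oc1cccc(c1)C[C@@H]2O[Si](C)(C)C(C)(C)C | intermediate
23 | ring A pinacol boronate of 22 (boron in place of bromine; not isolated) | CC1(C)OB(OC1(C)C)c1cc2cc(c1OCc1ccccc1)Oc1c(Cl)cc(cc1Cl)CCc1cccc(OCc3ccccc3)c1Oc1cccc(c1)C[C@@H]2O[Si](C)(C)C(C)(C)C | intermediate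
24 | macrocycle, ring A 3-hydroxy-4-benzyloxy-5-aryloxy, ring B 3,5-dichloro, ring C benzyl ether, (S)-silyl ether | Oc1cc2cc(c1OCc1ccccc1)Oc1c(Cl)cc(cc1Cl)CCc1cccc(OCc3ccccc3)c1Oc1cccc(c1)C[C@@H]2O[Si](C)(C)C(C)(C)C | intermediate
25 | (S)-O-tert-butyldimethylsilyl ether of the target | Oc1cc2cc(c1O)Oc1ccc(cc1)CCc1cccc(O)c1Oc1cccc(c1)C[C@@H]2O[Si](C)(C)C(C)(C)C | intermediate
26 | CNP0333307.1, (S)-carbinol | Oc1cc2cc(c1O)Oc1ccc(cc1)CCc1cccc(O)c1Oc1cccc(c1)C[C@@H]2O | target

## Step count and least certain steps

Total: 18 steps. Longest linear sequence: 16 steps (1 to 26 through steps 1–3, 5–7 and 9–18). Steps 4 and 8 are one-step branches.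

**Step 14 (key step).** Three things can go wrong.
- Loss of ring selectivity: ring B has a plain alkyl chain para to its phenol, while ring A has an electron-withdrawing benzylic silyloxy carbon there. This narrows the small gap between a dibromophenol and a dichlorophenol. Oxidation of ring B would close a ring of the same size through the wrong oxygen.
- Loss of the benzylic proton from the phenoxonium ion to a quinone methide, which would destroy the stereocentre.
- Electron transfer from the dialkoxy ring C, or methanol capture at an ortho carbon.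

A first remedy inside the same approach is Tl(NO3)3 (trivalent thallium) in methanol, an inner-sphere oxidant that engages phenols only.

The fallback changes the approach: the same O–C(ring A) bond is made by copper-catalysed intramolecular Ullmann etherification of a seco compound without halogen on ring B. It leaves the route at styrene 5 and returns at silyl ether 25.
- Hydroboration of 5 (alkylborane 8) and Suzuki coupling as in step 5 with (4-bromophenoxy)tri(propan-2-yl)silane F1 (from 4-bromophenol as in step 4) give methyl 3-{2-(benzyloxy)-6-[2-(4-{[tri(propan-2-yl)silyl]oxy}phenyl)ethyl]phenoxy}benzoate F2.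
- i-Bu2AlH gives the benzylic alcohol F3, and CBr4 with PPh3 the benzylic bromide F4.
- Its benzylic zinc bromide F5 adds to 3,4-bis(benzyloxy)-5-bromobenzaldehyde F6 (from 3-bromo-4,5-dihydroxybenzaldehyde, BnBr and K2CO3) to give the racemic carbinol F7.
- Dess–Martin oxidation gives the ketone F8, reduction as in step 11 the (S)-carbinol F9, and silylation as in step 12 the (S)-tert-butyldimethylsilyl ether F10.
- Buffered Bu4NF frees the ring B phenol to give the seco bromo phenol F11.
- CuI, N,N-dimethylglycine and Cs2CO3 in dioxane at high dilution and 100 °C close the ring to the tribenzyl macrocycle F12.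
- Hydrogenolysis (H2, Pd/C, EtOAc) of the three benzyl ethers gives 25.

This branch needs no chlorines and no late hydroxylation. Its weakness is oxidative addition of copper into an electron-rich aryl bromide flanked by a benzyloxy group, in an 18-membered closure.

**Step 16.** Most likely is slow oxidative addition of the palladium catalyst into the electron-rich C–Br bond, flanked by a benzyloxy group, with protodebromination taking over; forcing the reaction would start insertion into the C–Cl bonds. Fallback from 22 to 24 by stoichiometric organolithium chemistry: bromine–lithium exchange (n-BuLi, THF, −78 °C) gives the ring A aryllithium F13, B(OMe)3 gives the ring A dimethyl boronate F14, and H2O2 with aq NaOH in the same flask gives 24. Aryl chlorides do not exchange at this temperature.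

**Step 17.** Most likely is slow hydrogenolysis of the two C–Cl bonds flanked by the ether oxygen. The longer exposure or harder conditions then needed would put the benzylic C–O bond, now para to a free hydroxyl, and the silyl ether at risk. Fallback from 24 to 25 in two stages. Homogeneous hydride-transfer dechlorination with (IPr)Pd(allyl)Cl and NaOtBu in i-PrOH at 60 °C gives the dechlorinated dibenzyl ether F15, without a heterogeneous catalyst and without HCl. A short acid-free hydrogenolysis (H2, Pd(OH)2/C, EtOAc) then removes the two benzyl groups to give 25.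

**Step 2.** Most likely is a stalled coupling: the phenoxide is weakened by the ortho formyl group, flanked on both sides, and can bind copper as a chelate. Fallback from 2 to 4 by metal-free aryl transfer from trivalent iodine: bis[3-(methoxycarbonyl)phenyl]iodonium tetrafluoroborate F16 (from methyl 3-iodobenzoate, [3-(methoxycarbonyl)phenyl]boronic acid, mCPBA and BF3·OEt2) arylates the potassium phenoxide of 2 (KOtBu, THF, rt to 40 °C) and gives 4. Such salts arylate hindered phenols well.

**Step 11.** Most likely is poor facial selectivity, because the catalyst must tell an aryl group from an arylmethyl group by size alone. Fallback from 16 to 17 by a different recognition principle: Noyori asymmetric transfer hydrogenation with RuCl(p-cymene)[(S,S)-TsDPEN] and HCO2H–Et3N in CH2Cl2 at rt. The aryl ring on the carbonyl carbon is recognised by a CH–π contact, and the (S,S)-catalyst gives the (S)-alcohol, as it does with acetophenone. No new compound is made.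

## Further compounds

F1 | step 14 | (4-bromophenoxy)tri(propan-2-yl)silane | CC(C)[Si](C(C)C)(C(C)C)Oc1ccc(Br)cc1
F2 | step 14 | methyl 3-{2-(benzyloxy)-6-[2-(4-{[tri(propan-2-yl)silyl]oxy}phenyl)ethyl]phenoxy}benzoate | CC(C)[Si](C(C)C)(C(C)C)Oc1ccc(cc1)CCc1cccc(OCc2ccccc2)c1Oc1cccc(c1)C(=O)OC
F3 | step 14 | benzylic alcohol from F2 | CC(C)[Si](C(C)C)(C(C)C)Oc1ccc(cc1)CCc1cccc(OCc2ccccc2)c1Oc1cccc(c1)CO
F4 | step 14 | benzylic bromide from F3 | CC(C)[Si](C(C)C)(C(C)C)Oc1ccc(cc1)CCc1cccc(OCc2ccccc2)c1Oc1cccc(c1)CBr
F5 | step 14 | benzylic zinc bromide from F4 | CC(C)[Si](C(C)C)(C(C)C)Oc1ccc(cc1)CCc1cccc(OCc2ccccc2)c1Oc1cccc(c1)C[Zn]Br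
F6 | step 14 | 3,4-bis(benzyloxy)-5-bromobenzaldehyde | O=Cc1cc(Br)c(OCc2ccccc2)c(OCc2ccccc2)c1
F7 | step 14 | racemic carbinol from F5 and F6 | CC(C)[Si](C(C)C)(C(C)C)Oc1ccc(cc1)CCc1cccc(OCc2ccccc2)c1Oc1cccc(c1)CC(O)c1cc(Br)c(OCc2ccccc2)c(OCc2ccccc2)c1
F8 | step 14 | ketone from F7 | CC(C)[Si](C(C)C)(C(C)C)Oc1ccc(cc1)CCc1cccc(OCc2ccccc2)c1Oc1cccc(c1)CC(=O)c1cc(Br)c(OCc2ccccc2)c(OCc2ccccc2)c1
F9 | step 14 | (S)-carbinol from F8 | CC(C)[Si](C(C)C)(C(C)C)Oc1ccc(cc1)CCc1cccc(OCc2ccccc2)c1Oc1cccc(c1)C[C@H](O)c1cc(Br)c(OCc2ccccc2)c(OCc2ccccc2)c1
F10 | step 14 | (S)-tert-butyldimethylsilyl ether of F9 | CC(C)[Si](C(C)C)(C(C)C)Oc1ccc(cc1)CCc1cccc(OCc2ccccc2)c1Oc1cccc(c1)C[C@H](O[Si](C)(C)C(C)(C)C)c1cc(Br)c(OCc2ccccc2)c(OCc2ccccc2)c1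
F11 | step 14 | seco bromo phenol (ring B 4-hydroxy; ring A 3-bromo-4,5-bis(benzyloxy); (S)-silyl ether) | Oc1ccc(cc1)CCc1cccc(OCc2ccccc2)c1Oc1cccc(c1)C[C@H](O[Si](C)(C)C(C)(C)C)c1cc(Br)c(OCc2ccccc2)c(OCc2ccccc2)c1
F12 | step 14 | tribenzyl macrocycle, (S)-silyl ether | c1ccccc1COc1cc2cc(c1OCc1ccccc1)Oc1ccc(cc1)CCc1cccc(OCc3ccccc3)c1Oc1cccc(c1)C[C@@H]2O[Si](C)(C)C(C)(C)C
F13 | step 16 | ring A aryllithium from 22 | [Li]c1cc2cc(c1OCc1ccccc1)Oc1c(Cl)cc(cc1Cl)CCc1cccc(OCc3ccccc3)c1Oc1cccc(c1)C[C@@H]2O[Si](C)(C)C(C)(C)C
F14 | step 16 | ring A dimethyl boronate from F13 | COB(OC)c1cc2cc(c1OCc1ccccc1)Oc1c(Cl)cc(cc1Cl)CCc1cccc(OCc3ccccc3)c1Oc1cccc(c1)C[C@@H]2O[Si](C)(C)C(C)(C)C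
F15 | step 17 | dechlorinated dibenzyl ether of the macrocycle, (S)-silyl ether | Oc1cc2cc(c1OCc1ccccc1)Oc1ccc(cc1)CCc1cccc(OCc3ccccc3)c1Oc1cccc(c1)C[C@@H]2O[Si](C)(C)C(C)(C)C
F16 | step 2 | bis[3-(methoxycarbonyl)phenyl]iodonium tetrafluoroborate | COC(=O)c1cccc(c1)[I+]c1cccc(c1)C(=O)OC.F[B-](F)(F)F
F0 | step 11 | none | none
A1 | alternative 1 | seco bromo ketone (ring A methyl ketone; ring D bromide; tribenzyl ether) | CC(=O)c1cc(OCc2ccccc2)c(OCc2ccccc2)c(c1)Oc1ccc(cc1)CCc1cccc(OCc2ccccc2)c1Oc1cccc(Br)c1
A2 | alternative 1 | macrocyclic deoxybenzoin, tribenzyl ether | c1ccccc1COc1cc2cc(c1OCc1ccccc1)Oc1ccc(cc1)CCc1cccc(OCc3ccccc3)c1Oc1cccc(c1)CC2=O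
A3 | alternative 2 | seco primary iodide with ring C as 2-aryloxy-3-(triflyloxy)cyclohex-2-enone, (S)-silyl ether | O=C1CCCC(OS(=O)(=O)C(F)(F)F)=C1Oc1cccc(c1)C[C@H](O[Si](C)(C)C(C)(C)C)c1cc(OCc2ccccc2)c(OCc2ccccc2)c(c1)Oc1ccc(CCI)cc1
A4 | alternative 2 | macrocycle with ring C as 2-aryloxy-3-alkylcyclohex-2-enone, (S)-silyl ether | O=C1CCCC2=C1Oc1cccc(c1)C[C@H](O[Si](C)(C)C(C)(C)C)c1cc(OCc3ccccc3)c(OCc3ccccc3)c(c1)Oc1ccc(cc1)CC2
A5 | alternative 3 | seco ring D phenol with 2-fluoro-3-formyl ring C, (S)-silyl ether | O=Cc1cccc(CCc2ccc(cc2)Oc2cc(cc(OCc3ccccc3)c2OCc2ccccc2)[C@@H](O[Si](C)(C)C(C)(C)C)Cc2cccc(O)c2)c1F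
A6 | alternative 3 | macrocycle with formyl group at ring C carbon 3, (S)-silyl ether | O=Cc1cccc2c1Oc1cccc(c1)C[C@H](O[Si](C)(C)C(C)(C)C)c1cc(OCc3ccccc3)c(OCc3ccccc3)c(c1)Oc1ccc(cc1)CC2
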